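**Retrosynthetic overview**

1. The C5 hydroxyl is unmasked last, from the C5–B bond of boronate 10, by oxidation with retention.
2. Ring A of 10 is cut at C4–C4a and O1–C8a: O1, C2, C3 and C4 come from acylketene 8 (released from acyl Meldrum's acid 7, fragment 2), and C4a=C8a is the enol double bond of the ring B enol ether 4 (fragment 1).
3. Feature used (chromen-4-one numbering; ring A the pyranone, ring B the carbocycle): the C5 oxygen lies beta to the C4 carbonyl and allylic to the C4a=C8a enol unit, where an oxygen substituent would be eliminated or would ionise. A C5–B bond is inert in that position and serves as a latent hydroxyl of fixed configuration.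
4. 4 comes from cyclohex-2-en-1-one through its dimethyl ketal 2 by copper-catalysed enantioselective SN2' borylation, which sets C5 and places the enol double bond on the C4a side; 7 comes from Meldrum's acid and (13Z)-octadec-13-enoic acid.
5. Ring order: ring B is bought with cyclohexenone; ring A is the only ring formed (step 4).

Key step: step 4

Remark on the enol ether: ring B is carried as the methyl enol ether and not as a silyl enol ether. The ketal precursor lets the copper catalyst turn over without a proton source or a silylating agent (the expelled methoxide regenerates the copper alkoxide), and an O-methyl enol ether cannot be desilylated by the strongly acidic fragment 2; methanol is then the group lost from C8a.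

Assumption: the sense of induction in step 2 is assigned by analogy with acyclic allyl acetals; if the (R,R)-ligand gives the (R)-boronate, the equally available (S,S)-ligand is used. Acid 6 (cis-13-octadecenoic acid) is taken as a purchasable fatty acid.

**Route**

Step 1
Reactants: 1 cyclohex-2-en-1-one
Product: 2 3,3-dimethoxycyclohex-1-ene
Conditions: MeOSiMe3 (2.5 equiv), Me3SiOTf (2 mol %), CH2Cl2, −78 °C; pyridine quench, NaHCO3 wash, distillation
Reagents that add atoms: methoxytrimethylsilane, CO[Si](C)(C)C
Why: Noyori acetalisation, in which Me3SiOTf-catalysed exchange of the carbonyl oxygen for two methoxy groups is driven by formation of hexamethyldisiloxane and runs cold and aprotic, so that neither conjugate addition of methanol nor migration of the double bond should occur.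

Step 2
Reactants: 2 3,3-dimethoxycyclohex-1-ene; 3 bis(pinacolato)diboron (1.5 equiv)
Product: 4 2-[(1S)-3-methoxycyclohex-2-en-1-yl]-4,4,5,5-tetramethyl-1,3,2-dioxaborolane (fragment 1)
Conditions: CuCl (5 mol %), (R,R)-BenzP* [(R,R)-1,2-bis(tert-butylmethylphosphino)benzene] (5 mol %), KOt-Bu (10 mol %), THF, 0 °C; non-aqueous work-up, filtration through Et3N-deactivated silica
Reagents that add atoms: none
Why: Copper-catalysed enantioselective SN2' (gamma-selective) boryl substitution of an allyl acetal, in which the chiral bisphosphine–copper boryl adds across the ring alkene with boron on the distal carbon (the catalyst's choice of alkene face sets the C5 stereocentre) and beta-elimination of copper methoxide fixes the enol double bond between the future C4a and C8a and regenerates the copper alkoxide that reactivates B2pin2.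

Step 3
Reactants: 5 Meldrum's acid (2,2-dimethyl-1,3-dioxane-4,6-dione); 6 (13Z)-octadec-13-enoic acid
Product: 7 5-[(13Z)-octadec-13-enoyl]-2,2-dimethyl-1,3-dioxane-4,6-dione (fragment 2, present as its enol)
Conditions: DCC (1.1 equiv), DMAP (1.5 equiv), CH2Cl2, 0 → 23 °C; filtration, cold 5% aqueous KHSO4 wash; used without chromatography
Reagents that add atoms: none
Why: Carbodiimide-mediated C-acylation of Meldrum's acid (Steglich-type activation with DMAP as acyl-transfer agent and base), in which the doubly activated methylene is acylated at carbon to give the stable enol form of 7 and the isolated Z-alkene is not touched.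

Step 4
Reactants: 4 2-[(1S)-3-methoxycyclohex-2-en-1-yl]-4,4,5,5-tetramethyl-1,3,2-dioxaborolane (fragment 1, 1.3 equiv); 7 5-[(13Z)-octadec-13-enoyl]-2,2-dimethyl-1,3-dioxane-4,6-dione (fragment 2)
Product: 10 (5S)-2-[(12Z)-heptadec-12-en-1-yl]-5-(4,4,5,5-tetramethyl-1,3,2-dioxaborolan-2-yl)-5,6,7,8-tetrahydro-4H-chromen-4-one, via acylketene 8 (not isolated), via methoxy ketal cycloadduct 9 (not isolated)
Conditions: 4 in PhMe, 110 °C, argon sweep, 7 in PhMe added over 2 h; then CSA (10 mol %), 23 °C
Reagents that add atoms: none
Why: Hetero-Diels–Alder annulation of an acylketene with an enol ether: at 110 °C fragment 2 loses acetone and CO2 to give acylketene 8, whose ketene carbon (future C4) is attacked by the nucleophilic enol carbon of 4 (future C4a) while the acyl oxygen (O1) bonds to the methoxy-bearing carbon (C8a). The closest known reaction is the thermal union of acylated Meldrum's acids or dioxinones with alkyl enol ethers and enamines, followed by loss of alcohol or amine, which is an established 4-pyranone synthesis. Ring A closes in this [4+2] addition (in the stepwise limit, C-acylation followed by 6-exo-trig attack of the enolate oxygen on the oxocarbenium carbon) to give ketal 9, and acid-catalysed elimination of methanol across C4a–C8a then gives the pyranone. No lasting stereocentre is made, since C4a and C8a of 9 end up sp2, and the C5 centre from step 2 is not involved because a C–B bond beta to the C4 carbonyl and allylic to the enol unit can neither leave as an anion nor ionise. The step needs acylation at C4a and not at the other alpha-carbon, which the fixed position of the enol double bond secures, and it needs the [4+2] trapping to outrun proton transfer from acidic 7 to the enol ether and allyl transfer from boron; slow addition of 7 (low stationary concentration of acid and of 8), the argon sweep that removes acetone and methanol, and the low reactivity of a pinacol allylboronate should secure this.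

Step 5
Reactants: 10 (5S)-2-[(12Z)-heptadec-12-en-1-yl]-5-(4,4,5,5-tetramethyl-1,3,2-dioxaborolan-2-yl)-5,6,7,8-tetrahydro-4H-chromen-4-one
Product: 12 (5S)-2-[(12Z)-heptadec-12-en-1-yl]-5-hydroxy-5,6,7,8-tetrahydro-4H-chromen-4-one (target CNP0118262.1), via pinacol borate ester 11 (not isolated)
Conditions: NaBO3·4H2O (3 equiv), THF/H2O (1:1), 23 °C
Reagents that add atoms: sodium perborate (NaBO3·4H2O), [Na+].[Na+].O[B-]1(O)OO[B-](O)(O)OO1
Why: Stereoretentive oxidation of a boronic ester (Brown-type oxidation), in which hydroperoxide from perborate adds to boron and C5 migrates from boron to oxygen with retention to give 11, which is hydrolysed in the same flask, while the buffered, mildly basic medium should leave the pyranone and the Z-alkene untouched.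

**Compound list**

1 | cyclohex-2-en-1-one | O=C1C=CCCC1 | starting material
2 | 3,3-dimethoxycyclohex-1-ene | COC1(OC)C=CCCC1 | intermediate
3 | bis(pinacolato)diboron | CC1(C)OB(OC1(C)C)B1OC(C)(C)C(C)(C)O1 | starting material
4 | 2-[(1S)-3-methoxycyclohex-2-en-1-yl]-4,4,5,5-tetramethyl-1,3,2-dioxaborolane (fragment 1) | COC1=C[C@@H](B2OC(C)(C)C(C)(C)O2)CCC1 | intermediate
5 | Meldrum's acid (2,2-dimethyl-1,3-dioxane-4,6-dione) | CC1(C)OC(=O)CC(=O)O1 | starting material
6 | (13Z)-octadec-13-enoic acid | CCCC/C=C\CCCCCCCCCCCC(=O)O | starting material
7 | 5-[(13Z)-octadec-13-enoyl]-2,2-dimethyl-1,3-dioxane-4,6-dione (fragment 2) | CCCC/C=C\CCCCCCCCCCCC(=O)C1C(=O)OC(C)(C)OC1=O | intermediate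
8 | (15Z)-icosa-1,15-diene-1,3-dione (acylketene) | CCCC/C=C\CCCCCCCCCCCC(=O)C=C=O | intermediate
9 | (4aS,5S,8aS)-2-[(12Z)-heptadec-12-en-1-yl]-8a-methoxy-5-(4,4,5,5-tetramethyl-1,3,2-dioxaborolan-2-yl)-4a,5,6,7,8,8a-hexahydro-4H-chromen-4-one (cis-fused, C4a–C4 bond anti to the C5–B bond; C4a and C8a are erased in the same step) | CCCC/C=C\CCCCCCCCCCCC1=CC(=O)[C@@H]2[C@@H](B3OC(C)(C)C(C)(C)O3)CCC[C@]2(OC)O1 | intermediate
10 | (5S)-2-[(12Z)-heptadec-12-en-1-yl]-5-(4,4,5,5-tetramethyl-1,3,2-dioxaborolan-2-yl)-5,6,7,8-tetrahydro-4H-chromen-4-one | CCCC/C=C\CCCCCCCCCCCc1cc(=O)c2c(o1)CCC[C@@H]2B1OC(C)(C)C(C)(C)O1 | intermediate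
11 | (5S)-2-[(12Z)-heptadec-12-en-1-yl]-5-[(4,4,5,5-tetramethyl-1,3,2-dioxaborolan-2-yl)oxy]-5,6,7,8-tetrahydro-4H-chromen-4-one | CCCC/C=C\CCCCCCCCCCCc1cc(=O)c2c(o1)CCC[C@@H]2OB1OC(C)(C)C(C)(C)O1 | intermediate
12 | (5S)-2-[(12Z)-heptadec-12-en-1-yl]-5-hydroxy-5,6,7,8-tetrahydro-4H-chromen-4-one | CCCC/C=C\CCCCCCCCCCCc1cc(=O)c2c(o1)CCC[C@@H]2O | target

**Step count**

Total: 5 steps. Longest linear sequence: 4 steps (steps 1, 2, 4, 5); step 3 is the convergent branch.

**Steps most likely to fail**

Step 4. Proton transfer from the acidic acyl Meldrum's acid to the enol ether may move or destroy the enol double bond, and the acylketene may be consumed by liberated methanol or by dimerisation before it finds the hindered enol carbon. The fallback drops the boron carrier and brings ring B in as a 1,3-dione, with C5 set by reduction. It sets out from 7: heating 7 with commercial cyclohexane-1,3-dione and catalytic Et3N in toluene at 110 °C should acylate the dione enol at carbon with acylketene 8 to give 2-[(15Z)-3-oxoicos-15-enoyl]cyclohexane-1,3-dione F1, which is not isolated and is cyclodehydrated with CF3CO2H in CH2Cl2 to 2-[(12Z)-heptadec-12-en-1-yl]-7,8-dihydro-4H-chromene-4,5(6H)-dione F2. Asymmetric transfer hydrogenation of F2 with RuCl(p-cymene)[(S,S)-TsDPEN] in HCO2H/Et3N should reduce only the C5 ketone; by analogy with 1-tetralone the (S,S)-catalyst should give the (S)-carbinol, and neither the pyranone carbonyl nor the Z-alkene should react. The fallback comes back to the route at 12.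

Step 2. Facial discrimination in the borylcupration of the cyclic ketal may be weaker than with acyclic allyl acetals, so that 4 is formed with insufficient enantiomeric purity. The fallback secures the stereocentre with an enzyme and not with the copper catalyst. It sets out from 12, reached through steps 4 and 5 with the material as obtained: treatment with Candida antarctica lipase B and vinyl acetate in MTBE at 30 °C should, by the usual preference of lipases for the enantiomer shaped like (R)-1-phenylethanol, acetylate the minor (5R)-alcohol to (5R)-2-[(12Z)-heptadec-12-en-1-yl]-4-oxo-5,6,7,8-tetrahydro-4H-chromen-5-yl acetate F3, and unreacted (5S)-alcohol is separated by chromatography. The fallback comes back to the route at 12.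

Step 5. Hydroxide or hydroperoxide may add to C2 of the pyranone and open ring A, or the C5 carbinol may ionise, faster than the migration from boron to oxygen is completed. The fallback changes the oxidant class and removes water, base and peroxide. It sets out from 10: anhydrous trimethylamine N-oxide in THF at 65 °C should oxidise the C–B bond by the same 1,2-shift with retention and give borate ester 11, which is then cleaved separately on work-up with pH 7 buffer. The fallback comes back to the route at 11 and from there at 12; it makes no compound outside the list (entry F0).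

**Further compounds**

F1 | step 4 | 2-[(15Z)-3-oxoicos-15-enoyl]cyclohexane-1,3-dione | CCCC/C=C\CCCCCCCCCCCC(=O)CC(=O)C1C(=O)CCCC1=O
F2 | step 4 | 2-[(12Z)-heptadec-12-en-1-yl]-7,8-dihydro-4H-chromene-4,5(6H)-dione | CCCC/C=C\CCCCCCCCCCCc1cc(=O)c2c(o1)CCCC2=O
F3 | step 2 | (5R)-2-[(12Z)-heptadec-12-en-1-yl]-4-oxo-5,6,7,8-tetrahydro-4H-chromen-5-yl acetate | CCCC/C=C\CCCCCCCCCCCc1cc(=O)c2c(o1)CCC[C@H]2OC(C)=O
F0 | step 5 | none | none
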